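## The problem

The target is a germacranolide: a ten-membered carbocycle (C1–C10) trans-fused through C6 and C7 to an α-methylene-γ-lactone (O–C6, C7–C11(=C13H2)–C12=O). C1 is a carbinol, C4 carries the C15 hydroxymethyl group, C8 the (S)-2-methylbutanoate and C10 the C14 methyl group. Both ring alkenes (C4=C5 and C9=C10) are trisubstituted and cis within the ring, so each needs a geometry-defined construction before a strained medium ring is closed. C6, C7 and C8 are contiguous and can be set in one event. C1 lies across the C9=C10 alkene from C8, has no neighbour to direct it in an open chain, and must be set by a reagent or corrected on the ring. The fifth stereocentre is α to the side-chain ester carbonyl and must be brought in intact. The exocyclic methylene lactone is a Michael acceptor, the oxygens on C6 and C8 are both allylic and both γ to C12 (so O8 can compete for the lactone carbonyl), and the C1 and C15 allylic alcohols must be told apart; strong bases, nucleophiles and acids are therefore unwelcome late. The enabling feature is the array O6–C6 / C7–C11 / C8–O: it is the pattern of an erythro, trans-configured 2,3-epoxy alcohol (C6 carbinol, C7–C8 epoxide) opened at C7 with inversion by a carbon tethered to O6. Because that carbon is C11, a phosphonate on it can also deliver the C13 methylene.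

## Retrosynthesis

**C1–C10 (ring opening).** Removing the C15 silyl ether (31 ⇐ 30) and treating the C1 carbinol as the product of a reagent-controlled reduction of enone 29 leads to the C1-epimeric carbinols 28. Cutting C1–C10 in 28 gives aldehyde 27 with a (Z)-alkenyl iodide at C10. Unlike a cut at C5–C6 or C6–C7, this one creates no centre of the C6–C8 triad during cyclisation; the only new centre, C1, is an allylic carbinol that can be oxidised and reduced again. The precursor is an open chain with a finished lactone. The forward Nozaki–Hiyama–Kishi reaction must tolerate ester, lactone and exocyclic methylene and keep the C9=C10 geometry.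

**O8–acyl and the C1 oxidation level.** Aldehyde 27 comes from 25 by PMB removal (26) and oxidation. Ester 25 comes from alcohol 23 and (S)-2-methylbutanoic acid 24. Acylating before C1 is unmasked leaves only one free hydroxyl at each oxidation, and the forward esterification must not epimerise the α-centre of 24.

**C7–C11 and C11=C13 (key disconnection).** Lactone 23 is cut at C7–C11 and C11=C13 to the O6 diethylphosphonoacetate 21 and formaldehyde. Compared with cutting the lactone C–O bond or C6–C7 (allylation of an aldehyde), this makes O6 the tether: ring size then decides that C7 and not the allylic C8 is attacked, and C8 emerges as a free hydroxyl for the chiral ester. The precursor has no ring other than the epoxide and only reagent-set stereocentres. The forward step must give carbon alkylation in a 5-exo mode and then olefinate formaldehyde without a second base.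

**O6–C12.** Ester 21 is cut to epoxy alcohol 19 and diethylphosphonoacetic acid 20, a routine esterification that must not trigger Payne rearrangement.

**The epoxide.** Epoxy alcohol 19 is traced to racemic dienol 18 by a Sharpless kinetic-resolution epoxidation. One reagent thereby selects C6 and sets C7 and C8. The forward reaction must epoxidise the E-disubstituted C7=C8 alkene of one enantiomer and leave the C4=C5 alkene alone.

**C6–C7.** Dienol 18 is cut between C6 and C7 to enal 10 and enyne 15, joined through alkenylmetals 16 and 17. The neighbouring cut at C5–C6 would need a trisubstituted alkenylmetal of defined geometry and an aldehyde carrying the iodide. Hydrometalation of the alkyne instead sets the E C7=C8 alkene in the bond-forming step.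

**C3–C4 and the C4=C5 geometry.** Enal 10 comes from allylic alcohol 9, cut at C3–C4 to alkenyl iodide 4 and the alkylborane 8 from allyl ether 7. Iodide 4 comes from but-2-yne-1,4-diol 1 through 2 by directed trans-hydroalumination, which fixes the alkene geometry.

**C9=C10.** Enyne 15 comes from silylated enyne 14, cut at C9=C10 to 3-(trimethylsilyl)propynal 11 and the ethylidene unit of phosphonium salt 12 (α-iodoethylidene Wittig reaction).

## Roads not taken

**Alternative 1:** The cut is at C7–C8, with C8 joined through oxygen to C13, so that the precursor of A1 is a thirteen-membered diallylic ether. In the forward step n-BuLi would deprotonate the C8 ether methylene and a [2,3]-Wittig rearrangement would form C7–C8, contract the ring to the carbocycle and unveil C11=C13, giving A1.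
- Merits: the medium ring is never closed head-on, C7 and C8 are set in the ring-forming event, and C8 appears as a free hydroxyl. In ring formation this road is better than the chosen plan, which must accept a Nozaki–Hiyama–Kishi closure of a strained ring.
- Weak points: two allylic ether methylenes (C8 and C13) compete for deprotonation and each anion has [2,3] and [1,2] pathways. The C7/C8 configuration rests on the conformation of a macrocyclic transition state, not on a reagent. C12 arrives at the alcohol level and must be raised to the acid among three other silyl ethers, and O6 must be freed for lactonisation while O8 competes for C12.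
- Comparison: the chosen plan fixes C6–C8 by one reagent-controlled epoxidation and reaches the lactone at the right oxidation level with two protecting groups instead of five.

**Alternative 2:** The cut is at C5–C6 and at the lactone C–O bond. CrCl2 with catalytic NiCl2 would add a C5 alkenyl iodide to a C6 aldehyde, and the chromium alkoxide would close the lactone onto a C12 methyl ester, giving A2 with both rings formed.
- Merits: two rings in one step; C1 is set in an open chain, where reagent control is dependable; the endgame is only PMB/acyl exchange and desilylation. In step count after the key step and in control of C1 this road is as good as or better than the chosen plan.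
- Weak points: C6 is created during macrocyclisation, so its configuration relative to C7 depends on an unpredictable facial preference. The aldehyde precursor of A2 is branched at C7, which carries the acrylate and is flanked by the C8 ether, so enolisation would epimerise C7 or eliminate the C8 oxygen. The C7/C8 acrylate unit needs its own stereoselective synthesis.
- Comparison: the chosen plan settles the whole C6–C8 triad before any ring is closed and frees O8 directly for the chiral ester.

**Alternative 3:** The cut is at C2–C3 with C5–C10 re-formed, so that the precursor of A3 is a cyclohexanol (ring atoms C5–C10) with alkenyl groups on C10 and C5. KH and 18-crown-6 would trigger an anionic oxy-Cope rearrangement to the ten-membered C10 ketone A3.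
- Merits: this is the most dependable way to the ten-membered ring, the ring-cis C4=C5 geometry follows from the transition state, and C6–C8 are set on a cyclohexane. For ring formation it is better than the chosen plan.
- Weak points: A3 lacks the C14 methyl group, the C9=C10 alkene and the C1 oxygen, and C11/C12 are at the alkane/alcohol level. The endgame would need enolisation toward C9 and not C1, methyl introduction, stereoselective C1 oxidation on a flexible ring, two-level oxidation at C12, lactonisation, methylenation and PMB/acyl exchange.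
- Comparison: the chosen plan closes the ring with every carbon and oxygen in place and only the C1 configuration left to adjust.

Key step: step 11

Remark: atoms are numbered as in the germacranolide skeleton; the CIP labels of C7 and C8 change in some intermediates because iodine and acyl groups alter substituent ranking, while the spatial arrangement in the SMILES strings stays the same.

## Route

Step 1
Reactants: 1 but-2-yne-1,4-diol
Product: 2 4-[(tert-butyldimethylsilyl)oxy]but-2-yn-1-ol
Conditions: NaH (1.0 equiv), THF, 0 °C; TBSCl (1.0 equiv), 0 °C to rt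
Reagents that add atoms: tert-butyldimethylsilyl chloride, CC(C)(C)[Si](C)(C)Cl
Why: O-Silylation of the monosodium alkoxide of a symmetric diol should stop after one silyl group, which marks the future C15 oxygen and leaves the future C6 oxygen free.

Step 2
Reactants: 2 4-[(tert-butyldimethylsilyl)oxy]but-2-yn-1-ol
Product: 4 (2Z)-4-[(tert-butyldimethylsilyl)oxy]-3-iodobut-2-en-1-ol, via cyclic sodium alkenylalkoxyaluminate 3 (not isolated)
Conditions: NaAlH2(OCH2CH2OMe)2, THF, 0 °C to rt; EtOAc; I2, THF, −78 to 0 °C
Reagents that add atoms: iodine, II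
Why: Hydroxyl-directed trans-hydroalumination of the propargylic alcohol places aluminium on the distal alkyne carbon in a five-membered alkoxyaluminate, and iodinolysis with retention should give the (Z)-iodide. Iodine (later C3) is thereby cis to the future C6, which fixes the C4=C5 geometry.

Step 3
Reactants: 5 4-methoxybenzyl alcohol; 6 allyl bromide
Product: 7 allyl 4-methoxybenzyl ether
Conditions: NaH, THF/DMF, 0 °C to rt
Reagents that add atoms: none
Why: Williamson ether synthesis between a primary alkoxide and an allylic bromide.

Step 4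
Reactants: 7 allyl 4-methoxybenzyl ether; 4 (2Z)-4-[(tert-butyldimethylsilyl)oxy]-3-iodobut-2-en-1-ol
Product: 9 (2E)-3-{[(tert-butyldimethylsilyl)oxy]methyl}-6-[(4-methoxybenzyl)oxy]hex-2-en-1-ol, via alkyl-9-borabicyclononane 8 (not isolated)
Conditions: 9-BBN-H, THF, 0 °C to rt; then 4, Pd(dppf)Cl2 (5 mol %), AsPh3, Cs2CO3, DMF/THF/H2O, rt
Reagents that add atoms: none
Why: Anti-Markovnikov hydroboration of the terminal alkene followed by B-alkyl Suzuki–Miyaura coupling forms C3–C4 with retention of the alkenyl iodide geometry; the free allylic hydroxyl and the silyl ether are tolerated.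

Step 5
Reactants: 9 (2E)-3-{[(tert-butyldimethylsilyl)oxy]methyl}-6-[(4-methoxybenzyl)oxy]hex-2-en-1-ol
Product: 10 (2E)-3-{[(tert-butyldimethylsilyl)oxy]methyl}-6-[(4-methoxybenzyl)oxy]hex-2-enal
Conditions: MnO2, CH2Cl2, rt
Reagents that add atoms: none
Why: Allylic oxidation with MnO2 is selective for the allylic alcohol and neutral, so the alkene geometry should be preserved.

Step 6
Reactants: 11 3-(trimethylsilyl)prop-2-ynal; 12 ethyltriphenylphosphonium bromide
Product: 14 [(3Z)-4-iodopent-3-en-1-yn-1-yl]trimethylsilane, via 1-iodoethyl(triphenyl)phosphonium iodide 13 (not isolated)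
Conditions: 12, n-BuLi, THF, 0 °C; I2, −78 °C; NaN(SiMe3)2, −78 to −20 °C; 11, −78 °C to rt
Reagents that add atoms: iodine, II
Why: Stork–Zhao-type α-iodoethylidene Wittig olefination: the ethylidene ylide is iodinated and deprotonated in the flask, and the non-stabilised iodo ylide should give the (Z)-iodoalkene through the kinetically preferred cis-oxaphosphetane. This fixes the C9=C10 geometry (iodine, later C1, cis to the future C8).

Step 7
Reactants: 14 [(3Z)-4-iodopent-3-en-1-yn-1-yl]trimethylsilane
Product: 15 (3Z)-4-iodopent-3-en-1-yne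
Conditions: K2CO3 (cat.), MeOH, 0 °C; product kept in solution
Reagents that add atoms: none
Why: Methoxide-mediated protiodesilylation of an alkynylsilane; the alkenyl iodide is inert.

Step 8
Reactants: 15 (3Z)-4-iodopent-3-en-1-yne; 10 (2E)-3-{[(tert-butyldimethylsilyl)oxy]methyl}-6-[(4-methoxybenzyl)oxy]hex-2-enal
Product: 18 racemic (2Z,4E,7E)-8-{[(tert-butyldimethylsilyl)oxy]methyl}-2-iodo-11-[(4-methoxybenzyl)oxy]undeca-2,4,7-trien-6-ol, via dienylzirconocene chloride 16 (not isolated), via dienyl(methyl)zinc 17 (not isolated)
Conditions: Cp2Zr(H)Cl, CH2Cl2, rt; Me2Zn, toluene, −65 °C; then 10, 0 °C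
Reagents that add atoms: none
Why: syn-Hydrozirconation of the terminal alkyne gives the (E)-alkenylzirconocene, and transmetalation to zinc followed by 1,2-addition to the enal forms C6–C7 with the E C7=C8 alkene. The alkenyl iodide is untouched and C6 is formed racemic.

Step 9
Reactants: 18 racemic (2Z,4E,7E)-8-{[(tert-butyldimethylsilyl)oxy]methyl}-2-iodo-11-[(4-methoxybenzyl)oxy]undeca-2,4,7-trien-6-ol
Product: 19 (1R,2E)-1-{(2R,3R)-3-[(1Z)-2-iodoprop-1-en-1-yl]oxiran-2-yl}-3-{[(tert-butyldimethylsilyl)oxy]methyl}-6-[(4-methoxybenzyl)oxy]hex-2-en-1-ol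
Conditions: Ti(OiPr)4 (0.2 equiv), D-(−)-diisopropyl tartrate (0.24 equiv), t-BuOOH (0.6 equiv), 4 Å molecular sieves, CH2Cl2, −20 °C, stopped near half conversion
Reagents that add atoms: tert-butyl hydroperoxide, CC(C)(C)OO
Why: Sharpless kinetic-resolution epoxidation: with the D-tartrate the (6S)-enantiomer is the fast one at the E-disubstituted C7=C8 alkene and gives the erythro trans-epoxy alcohol, so C6 is selected and C7 and C8 are set by the reagent. For this enantiomer the C4=C5 alkene is the mismatched site and carries a substituent cis to the carbinol, so it should react slowly; the (6R)-enantiomer of 18 is separated.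

Step 10
Reactants: 19 (1R,2E)-1-{(2R,3R)-3-[(1Z)-2-iodoprop-1-en-1-yl]oxiran-2-yl}-3-{[(tert-butyldimethylsilyl)oxy]methyl}-6-[(4-methoxybenzyl)oxy]hex-2-en-1-ol; 20 diethylphosphonoacetic acid
Product: 21 (1R,2E)-1-{(2S,3R)-3-[(1Z)-2-iodoprop-1-en-1-yl]oxiran-2-yl}-3-{[(tert-butyldimethylsilyl)oxy]methyl}-6-[(4-methoxybenzyl)oxy]hex-2-en-1-yl (diethoxyphosphoryl)acetate
Conditions: DCC, DMAP (cat.), CH2Cl2, 0 °C to rt
Reagents that add atoms: none
Why: Steglich esterification of the secondary epoxy alcohol under near-neutral conditions, which should avoid Payne rearrangement and epoxide opening.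

Step 11
Reactants: 21 (1R,2E)-1-{(2S,3R)-3-[(1Z)-2-iodoprop-1-en-1-yl]oxiran-2-yl}-3-{[(tert-butyldimethylsilyl)oxy]methyl}-6-[(4-methoxybenzyl)oxy]hex-2-en-1-yl (diethoxyphosphoryl)acetate
Product: 23 (4R,5R)-4-[(1S,2Z)-1-hydroxy-3-iodobut-2-en-1-yl]-5-[(1E)-2-{[(tert-butyldimethylsilyl)oxy]methyl}-5-[(4-methoxybenzyl)oxy]pent-1-en-1-yl]-3-methylideneoxolan-2-one, via α-phosphono lactone 22 (not isolated)
Conditions: NaH (1.05 equiv), THF, 0 to 50 °C; then (CH2O)n, 0 °C to rt
Reagents that add atoms: formaldehyde (as paraformaldehyde), C=O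
Why: Proposed new method: NaH deprotonates the phosphonoacetate to a sodium-chelated, carbon-nucleophilic anion, and on warming C11 should attack C7 from the side opposite the epoxide oxygen, a 5-exo-tet closure that forms C7–C11 and the γ-lactone and releases the C8 alkoxide. That alkoxide should take the acidic α-phosphoryl proton of 22, so the single equivalent of base is relayed to C11 and the phosphonate anion olefinates formaldehyde (Horner–Wadsworth–Emmons reaction) to give C11=C13 and sodium diethyl phosphate. The closest known reaction types are the intermolecular opening of epoxides by sodium trialkyl phosphonoacetates with lactonisation and formaldehyde olefination, the exo-selective intramolecular opening of epoxides by tethered stabilised carbanions, and the formaldehyde olefination of α-phosphono-γ-lactones made by carbenoid C–H insertion of ester-tethered diazophosphonoacetates; new here are the ester oxygen inside the closing ring and the use of the released alkoxide as the base. C7 is the only centre changed: backside attack inverts it, so the trans-epoxide of the erythro epoxy alcohol gives the trans-disubstituted lactone, while C6 and C8 keep their configuration. The step needs attack at C7 and not at the allylic C8 (6-endo), and carbon instead of oxygen alkylation; the five-membered transition state, the absence of any Lewis acid that would loosen the allylic C8–O bond, and sodium chelation of the phosphoryl and carbonyl oxygens are relied on for this. Relactonisation to O8 is not expected, because that lactone would be cis-disubstituted and the alkoxide is quenched internally.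

Step 12
Reactants: 23 (4R,5R)-4-[(1S,2Z)-1-hydroxy-3-iodobut-2-en-1-yl]-5-[(1E)-2-{[(tert-butyldimethylsilyl)oxy]methyl}-5-[(4-methoxybenzyl)oxy]pent-1-en-1-yl]-3-methylideneoxolan-2-one; 24 (2S)-2-methylbutanoic acid
Product: 25 (1S,2Z)-1-[(2R,3S)-2-[(1E)-2-{[(tert-butyldimethylsilyl)oxy]methyl}-5-[(4-methoxybenzyl)oxy]pent-1-en-1-yl]-4-methylidene-5-oxooxolan-3-yl]-3-iodobut-2-en-1-yl (2S)-2-methylbutanoate
Conditions: DCC, DMAP (cat.), CH2Cl2, 0 °C
Reagents that add atoms: none
Why: Steglich esterification of the only free hydroxyl; at 0 °C with catalytic DMAP the α-centre of the branched acid should survive, and C8 is acylated before any oxidation step.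

Step 13
Reactants: 25 the O8 (2S)-2-methylbutanoate named in step 12
Product: 26 (1S,2Z)-1-[(2R,3S)-2-[(1E)-2-{[(tert-butyldimethylsilyl)oxy]methyl}-5-hydroxypent-1-en-1-yl]-4-methylidene-5-oxooxolan-3-yl]-3-iodobut-2-en-1-yl (2S)-2-methylbutanoate
Conditions: DDQ, CH2Cl2/pH 7 buffer, 0 °C
Reagents that add atoms: none
Why: Oxidative cleavage of the 4-methoxybenzyl ether by DDQ frees only the C1 hydroxyl; silyl ether, esters and the isolated alkenes are inert.

Step 14
Reactants: 26 the C1 alcohol named in step 13
Product: 27 (1S,2Z)-1-[(2R,3S)-2-[(1E)-2-{[(tert-butyldimethylsilyl)oxy]methyl}-5-oxopent-1-en-1-yl]-4-methylidene-5-oxooxolan-3-yl]-3-iodobut-2-en-1-yl (2S)-2-methylbutanoate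
Conditions: Dess–Martin periodinane, CH2Cl2, 0 °C to rt
Reagents that add atoms: none
Why: Dess–Martin oxidation of the single primary alcohol to the aldehyde under mild conditions.

Step 15
Reactants: 27 the C1 aldehyde named in step 14
Product: 28 (6R,7R,8R,4E,9Z)-15-[(tert-butyldimethylsilyl)oxy]-1-hydroxy-8-[(2S)-2-methylbutanoyloxy]germacra-4,9,11(13)-trien-12,6-olide (C1 epimers)
Conditions: CrCl2 (10 equiv), NiCl2 (2 mol % of Cr), DMSO/THF, 0.002 M, slow addition, rt
Reagents that add atoms: none
Why: Nozaki–Hiyama–Kishi reaction: nickel-mediated formation of the alkenylchromium species from the trisubstituted (Z)-iodide with retention, and its chemoselective addition to the aldehyde, should close C1–C10. Esters and the lactone are tolerated, and C1 is formed without control.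

Step 16
Reactants: 28 the C1-epimeric macrocyclic carbinols named in step 15
Product: 29 (6R,7R,8R,4E,9Z)-15-[(tert-butyldimethylsilyl)oxy]-8-[(2S)-2-methylbutanoyloxy]-1-oxogermacra-4,9,11(13)-trien-12,6-olide
Conditions: Dess–Martin periodinane, CH2Cl2, rt
Reagents that add atoms: none
Why: Dess–Martin oxidation of the only free (allylic) hydroxyl converges both C1 epimers on one enone.

Step 17
Reactants: 29 the C1 enone named in step 16
Product: 30 (1S,6R,7R,8R,4E,9Z)-15-[(tert-butyldimethylsilyl)oxy]-1-hydroxy-8-[(2S)-2-methylbutanoyloxy]germacra-4,9,11(13)-trien-12,6-olide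
Conditions: (R)-2-methyl-CBS-oxazaborolidine (0.3 equiv), catecholborane, toluene, −78 °C
Reagents that add atoms: none
Why: Corey–Bakshi–Shibata reduction: the α-methylalkenyl arm (C10) acts as the large group and C2 as the small one, so the (R)-catalyst should deliver hydride to the face that gives the 1S carbinol. Catecholborane at −78 °C reduces the ketone 1,2 and should spare the acrylate and the esters.

Step 18
Reactants: 30 the (1S)-carbinol named in step 17
Product: 31 (1S,6R,7R,8R,4E,9Z)-1,15-dihydroxy-8-[(2S)-2-methylbutanoyloxy]germacra-4,9,11(13)-trien-12,6-olide (CNP0526758.1)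
Conditions: HF·pyridine, pyridine/THF, 0 °C to rt
Reagents that add atoms: none
Why: Buffered fluoride desilylation of the primary allylic silyl ether; the mildly acidic medium avoids acyl migration, Michael addition and relactonisation.

## Compound list

1 | but-2-yne-1,4-diol | OCC#CCO | starting material
2 | 4-[(tert-butyldimethylsilyl)oxy]but-2-yn-1-ol | OCC#CCO[Si](C)(C)C(C)(C)C | intermediate
3 | cyclic sodium alkenylalkoxyaluminate of 2 (Al on the alkene carbon bearing CH2OTBS, bound to O1 in a five-membered ring) | COCCO[Al-]1(OCCOC)OCC=C1CO[Si](C)(C)C(C)(C)C.[Na+] | intermediate (not isolated)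
4 | (2Z)-4-[(tert-butyldimethylsilyl)oxy]-3-iodobut-2-en-1-ol | OC/C=C(\I)CO[Si](C)(C)C(C)(C)C | intermediate
5 | 4-methoxybenzyl alcohol | COc1ccc(CO)cc1 | starting material
6 | allyl bromide | C=CCBr | starting material
7 | allyl 4-methoxybenzyl ether | C=CCOCc1ccc(OC)cc1 | intermediate
8 | 9-{3-[(4-methoxybenzyl)oxy]propyl}-9-borabicyclo[3.3.1]nonane | COc1ccc(COCCCB2C3CCCC2CCC3)cc1 | intermediate (not isolated)
9 | (2E)-3-{[(tert-butyldimethylsilyl)oxy]methyl}-6-[(4-methoxybenzyl)oxy]hex-2-en-1-ol | OC/C=C(\CCCOCc1ccc(OC)cc1)CO[Si](C)(C)C(C)(C)C | intermediate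
10 | (2E)-3-{[(tert-butyldimethylsilyl)oxy]methyl}-6-[(4-methoxybenzyl)oxy]hex-2-enal | O=C/C=C(\CCCOCc1ccc(OC)cc1)CO[Si](C)(C)C(C)(C)C | intermediate
11 | 3-(trimethylsilyl)prop-2-ynal | C[Si](C)(C)C#CC=O | starting material
12 | ethyltriphenylphosphonium bromide | CC[P+](c1ccccc1)(c1ccccc1)c1ccccc1.[Br-] | starting material
13 | (1-iodoethyl)triphenylphosphonium iodide | CC(I)[P+](c1ccccc1)(c1ccccc1)c1ccccc1.[I-] | intermediate (not isolated)
14 | [(3Z)-4-iodopent-3-en-1-yn-1-yl]trimethylsilane | C[Si](C)(C)C#C/C=C(/C)I | intermediate
15 | (3Z)-4-iodopent-3-en-1-yne | C#C/C=C(/C)I | intermediate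
16 | chlorobis(cyclopentadienyl)[(1E,3Z)-4-iodopenta-1,3-dien-1-yl]zirconium (cyclopentadienyl rings drawn σ-bonded) | Cl[Zr](/C=C/C=C(/C)I)(C1C=CC=C1)C1C=CC=C1 | intermediate (not isolated)
17 | [(1E,3Z)-4-iodopenta-1,3-dien-1-yl](methyl)zinc | C[Zn]/C=C/C=C(/C)I | intermediate (not isolated)
18 | racemic (2Z,4E,7E)-8-{[(tert-butyldimethylsilyl)oxy]methyl}-2-iodo-11-[(4-methoxybenzyl)oxy]undeca-2,4,7-trien-6-ol (C6 carbinol) | OC(/C=C(\CCCOCc1ccc(OC)cc1)CO[Si](C)(C)C(C)(C)C)/C=C/C=C(/C)I | intermediate
19 | (1R,2E)-1-{(2R,3R)-3-[(1Z)-2-iodoprop-1-en-1-yl]oxiran-2-yl}-3-{[(tert-butyldimethylsilyl)oxy]methyl}-6-[(4-methoxybenzyl)oxy]hex-2-en-1-ol (6R,7R,8R; erythro, trans-epoxide) | O[C@H](/C=C(/CO[Si](C)(C)C(C)(C)C)CCCOCc1ccc(OC)cc1)[C@H]1O[C@@H]1/C=C(C)\I | intermediate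
20 | diethylphosphonoacetic acid | CCOP(=O)(CC(=O)O)OCC | starting material
21 | O6 (diethoxyphosphoryl)acetate of 19 (6R,7S,8R) | CCOP(=O)(OCC)CC(=O)O[C@H](/C=C(/CO[Si](C)(C)C(C)(C)C)CCCOCc1ccc(OC)cc1)[C@H]1O[C@@H]1/C=C(C)\I | intermediate
22 | diethyl [(4R,5R)-4-[(1S,2Z)-1-hydroxy-3-iodobut-2-en-1-yl]-5-[(1E)-2-{[(tert-butyldimethylsilyl)oxy]methyl}-5-[(4-methoxybenzyl)oxy]pent-1-en-1-yl]-2-oxooxolan-3-yl]phosphonate (C11 epimers; formed as its sodium salts) | CCOP(=O)(OCC)C1C(=O)O[C@H](/C=C(/CO[Si](C)(C)C(C)(C)C)CCCOCc2ccc(OC)cc2)[C@H]1[C@H](O)/C=C(C)\I | intermediate (not isolated)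
23 | (4R,5R)-4-[(1S,2Z)-1-hydroxy-3-iodobut-2-en-1-yl]-5-[(1E)-2-{[(tert-butyldimethylsilyl)oxy]methyl}-5-[(4-methoxybenzyl)oxy]pent-1-en-1-yl]-3-methylideneoxolan-2-one (trans lactone, free C8 hydroxyl) | C=C1C(=O)O[C@H](/C=C(/CO[Si](C)(C)C(C)(C)C)CCCOCc2ccc(OC)cc2)[C@H]1[C@H](O)/C=C(C)\I | intermediate
24 | (2S)-2-methylbutanoic acid | CC[C@H](C)C(=O)O | starting material
25 | O8 (2S)-2-methylbutanoate of 23 (6R,7S,8S; C1 PMB ether) | C=C1C(=O)O[C@H](/C=C(/CO[Si](C)(C)C(C)(C)C)CCCOCc2ccc(OC)cc2)[C@H]1[C@H](OC(=O)[C@@H](C)CC)/C=C(C)\I | intermediate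
26 | C1 primary alcohol from 25 | C=C1C(=O)O[C@H](/C=C(/CO[Si](C)(C)C(C)(C)C)CCCO)[C@H]1[C@H](OC(=O)[C@@H](C)CC)/C=C(C)\I | intermediate
27 | C1 aldehyde from 26 | C=C1C(=O)O[C@H](/C=C(/CO[Si](C)(C)C(C)(C)C)CCC=O)[C@H]1[C@H](OC(=O)[C@@H](C)CC)/C=C(C)\I | intermediate
28 | (6R,7R,8R,4E,9Z)-15-[(tert-butyldimethylsilyl)oxy]-1-hydroxy-8-[(2S)-2-methylbutanoyloxy]germacra-4,9,11(13)-trien-12,6-olide, both C1 epimers | C=C1C(=O)O[C@@H]2/C=C(/CO[Si](C)(C)C(C)(C)C)CCC(O)/C(C)=C\[C@@H](OC(=O)[C@@H](C)CC)[C@@H]12 | intermediate
29 | (6R,7R,8R,4E,9Z)-15-[(tert-butyldimethylsilyl)oxy]-8-[(2S)-2-methylbutanoyloxy]-1-oxogermacra-4,9,11(13)-trien-12,6-olide | C=C1C(=O)O[C@@H]2/C=C(/CO[Si](C)(C)C(C)(C)C)CCC(=O)/C(C)=C\[C@@H](OC(=O)[C@@H](C)CC)[C@@H]12 | intermediate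
30 | (1S,6R,7R,8R,4E,9Z)-15-[(tert-butyldimethylsilyl)oxy]-1-hydroxy-8-[(2S)-2-methylbutanoyloxy]germacra-4,9,11(13)-trien-12,6-olide | C=C1C(=O)O[C@@H]2/C=C(/CO[Si](C)(C)C(C)(C)C)CC[C@H](O)/C(C)=C\[C@@H](OC(=O)[C@@H](C)CC)[C@@H]12 | intermediate
31 | (1S,6R,7R,8R,4E,9Z)-1,15-dihydroxy-8-[(2S)-2-methylbutanoyloxy]germacra-4,9,11(13)-trien-12,6-olide | C=C1C(=O)O[C@@H]2/C=C(/CO)CC[C@H](O)/C(C)=C\[C@@H](OC(=O)[C@@H](C)CC)[C@@H]12 | target

## Step count and least certain steps

Total: 18 steps. Longest linear sequence: 15 steps (from 1 through steps 1, 2, 4, 5 and 8–18); step 3 and steps 6–7 are side branches.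

**Step 11 (key step).**
- What may go wrong: closure through the enolate oxygen instead of carbon, or opening at the allylic C8. The tethered ester prefers the conformation in which its carbonyl oxygen, not C11, lies near C7, and the nucleophilic carbon belongs to an enolate inside the forming five-membered ring. A slow closure would also leave time for intermolecular alkylation.
- Fallback (known reactions, lactone built by aldol chemistry): sets out from enal 10 and returns at 23. Methyl 4-chloro-4-oxobutanoate is acylated onto 1-(trimethylsilyl)propyne (AlCl3) to give methyl 4-oxohept-5-ynoate F1, and hydroiodination (NaI, AcOH) gives methyl (5Z)-6-iodo-4-oxohept-5-enoate F2. The (Z)-boron enolate of F2 (Ipc2BOTf, the antipode that leads to the 6R carbinol, i-Pr2NEt) adds to 10 to give the syn-aldol adduct F3. Hydroxyl-directed Evans–Saksena reduction (Me4NBH(OAc)3, AcOH/MeCN) gives the 1,3-anti diol ester F4. Mild acid closes F4 to the trans hydroxy lactone F5; the lactone to O8 would be cis-disubstituted. α-Methylenation through the Mannich base F6 (lithium diisopropylamide, Eschenmoser's salt; then MeI and NaHCO3) gives 23.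

**Step 15.**
- What may go wrong: capture of the alkenylnickel or alkenylchromium intermediate by the exocyclic acrylate (six-membered carbocyclisation onto C13), or reduction of the acrylate by divalent chromium, while closure of the strained ring is slow; oligomerisation is the second concern.
- Fallback (methylenation postponed until after ring closure): sets out from 22, isolated by quenching step 11 before formaldehyde is added, and returns at 28. Esterification of 22 with 24 (DCC, DMAP) gives the phosphono lactone ester F7. DDQ gives the C1 alcohol F8 and Dess–Martin oxidation the aldehyde F9. CrCl2/NiCl2 closure gives the macrocyclic phosphono lactone F10, with no acrylate present. Horner–Wadsworth–Emmons reaction of F10 (K2CO3, aqueous formaldehyde, THF) gives 28.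

**Step 9.**
- What may go wrong: incomplete discrimination, either between the enantiomers or between the two allylic alkenes of the divinyl carbinol, and opening of the vinyl epoxide by alkoxide. Half of the convergent material would be lost and enantiomeric purity would erode.
- Fallback (C6 set by asymmetric catalysis instead of resolution): sets out from 10 and 15 and returns at 19. Alkenylzinc 17 is added to 10 in the presence of a chiral amino alcohol ligand (3-exo-morpholinoisoborneol, the antipode that leads to the 6S carbinol) to give the (6S)-dienol F11. The epoxidation with D-(−)-diisopropyl tartrate is then run to full conversion as a matched, reagent-controlled reaction, giving 19.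

**Step 17.**
- What may go wrong: poor facial selectivity, because the conformation of the ten-membered enone (peripheral attack) may override the catalyst.
- Fallback (inversion instead of reduction): sets out from 28 and returns at 30. The C1 epimers of 28 are separated; the 1S epimer is 30. The 1R epimer is inverted by Mitsunobu reaction with chloroacetic acid (PPh3, diisopropyl azodicarboxylate) to give the (1S)-chloroacetate F12. Thiourea (NaHCO3, EtOH) removes the chloroacetyl group without touching the 2-methylbutanoate, giving 30.

**Step 6.**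
- What may go wrong: low conversion and erosion of the Z/E ratio, because iodination of the ylide competes with formation of non-iodinated and di-iodinated ylides and the ynal is a sensitive partner.
- Fallback (geometry set by selective cross-coupling instead of Wittig selectivity): sets out from 11 and returns at 14. Corey–Fuchs-type dibromo-olefination (CBr4, PPh3) gives (4,4-dibromobut-3-en-1-yn-1-yl)trimethylsilane F13. Negishi coupling with MeZnCl (Pd(DPEphos)Cl2) replaces the bromide trans to the alkynyl group to give [(3Z)-4-bromopent-3-en-1-yn-1-yl]trimethylsilane F14. Copper-catalysed halogen exchange (CuI, a 1,2-diamine ligand, NaI, dioxane, heat) gives 14 with retention.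

## Further compounds

F1 | step 11 | methyl 4-oxohept-5-ynoate | COC(=O)CCC(=O)C#CC
F2 | step 11 | methyl (5Z)-6-iodo-4-oxohept-5-enoate | COC(=O)CCC(=O)/C=C(/C)I
F3 | step 11 | syn-aldol adduct of F2 and 10 (C6 carbinol, C8 ketone, C12 methyl ester) | COC(=O)C[C@@H]([C@H](O)/C=C(/CO[Si](C)(C)C(C)(C)C)CCCOCc1ccc(OC)cc1)C(=O)/C=C(/C)I
F4 | step 11 | 1,3-anti C6,C8-diol methyl ester | COC(=O)C[C@@H]([C@H](O)/C=C(/CO[Si](C)(C)C(C)(C)C)CCCOCc1ccc(OC)cc1)[C@H](O)/C=C(C)\I
F5 | step 11 | trans hydroxy lactone lacking C13 (C11 methylene analogue of 23) | O=C1O[C@H](/C=C(/CO[Si](C)(C)C(C)(C)C)CCCOCc2ccc(OC)cc2)[C@H](C1)[C@H](O)/C=C(C)\I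
F6 | step 11 | α-(dimethylaminomethyl) lactone (Mannich base, C11 epimers) | CN(C)CC1C(=O)O[C@H](/C=C(/CO[Si](C)(C)C(C)(C)C)CCCOCc2ccc(OC)cc2)[C@H]1[C@H](O)/C=C(C)\I
F7 | step 15 | O8 (2S)-2-methylbutanoate of α-phosphono lactone 22 | CCOP(=O)(OCC)C1C(=O)O[C@H](/C=C(/CO[Si](C)(C)C(C)(C)C)CCCOCc2ccc(OC)cc2)[C@H]1[C@H](OC(=O)[C@@H](C)CC)/C=C(C)\I
F8 | step 15 | C1 alcohol from F7 | CCOP(=O)(OCC)C1C(=O)O[C@H](/C=C(/CO[Si](C)(C)C(C)(C)C)CCCO)[C@H]1[C@H](OC(=O)[C@@H](C)CC)/C=C(C)\I
F9 | step 15 | C1 aldehyde from F8 | CCOP(=O)(OCC)C1C(=O)O[C@H](/C=C(/CO[Si](C)(C)C(C)(C)C)CCC=O)[C@H]1[C@H](OC(=O)[C@@H](C)CC)/C=C(C)\I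
F10 | step 15 | macrocyclic α-phosphono lactone with C1 carbinol (C1 and C11 epimers) | CCOP(=O)(OCC)C1C(=O)O[C@@H]2/C=C(/CO[Si](C)(C)C(C)(C)C)CCC(O)/C(C)=C\[C@@H](OC(=O)[C@@H](C)CC)[C@@H]12
F11 | step 9 | (6S)-enantiomer of dienol 18 | O[C@H](/C=C(\CCCOCc1ccc(OC)cc1)CO[Si](C)(C)C(C)(C)C)/C=C/C=C(/C)I
F12 | step 17 | (1S)-chloroacetate of 30 | C=C1C(=O)O[C@@H]2/C=C(/CO[Si](C)(C)C(C)(C)C)CC[C@H](OC(=O)CCl)/C(C)=C\[C@@H](OC(=O)[C@@H](C)CC)[C@@H]12
F13 | step 6 | (4,4-dibromobut-3-en-1-yn-1-yl)trimethylsilane | C[Si](C)(C)C#CC=C(Br)Br
F14 | step 6 | [(3Z)-4-bromopent-3-en-1-yn-1-yl]trimethylsilane | C[Si](C)(C)C#C/C=C(/C)Br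
A1 | alternative 1 | ten-membered C8 carbinol with the C7 2-propenyl unit (C12 triethylsilyl ether; C1, C6 and C15 tert-butyldimethylsilyl ethers) | C=C(CO[Si](CC)(CC)CC)[C@H]1[C@H](O[Si](C)(C)C(C)(C)C)/C=C(/CO[Si](C)(C)C(C)(C)C)CC[C@H](O[Si](C)(C)C(C)(C)C)/C(C)=C\[C@H]1O
A2 | alternative 2 | protected germacranolide with both rings closed (C8 PMB ether; C1 and C15 tert-butyldimethylsilyl ethers) | C=C1C(=O)O[C@@H]2/C=C(/CO[Si](C)(C)C(C)(C)C)CC[C@H](O[Si](C)(C)C(C)(C)C)/C(C)=C\[C@@H](OCc3ccc(OC)cc3)[C@@H]12
A3 | alternative 3 | ten-membered C10 ketone with ring-cis C4=C5 (C6, C12 and C15 silyl ethers; C8 PMB ether) | O=C1CCC/C(CO[Si](C)(C)C(C)(C)C)=C\[C@@H](O[Si](C)(C)C(C)(C)C)[C@H](CCO[Si](C)(C)C(C)(C)C)[C@H](OCc2ccc(OC)cc2)C1
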